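**Retrosynthetic overview** (chain numbered from the benzylic carbon C1 to the terminal methyl C16)

- The route rests on the C3=O / C5=O pair separated only by C4H2: this 1,3-dioxygenated unit is read as a cyclopropane made of C3, C4 and C5 with a hydroxyl on C5, whose C3–C5 bond is cut while O2 is placed on C3.
- Target 12 ⇐ debenzylation of diketone 11 ⇐ oxidation of β-hydroxy ketone 10 ⇐ O–O reduction of 1,2-dioxolan-3-ol 9.
- 9 ⇐ manganese-catalysed aerobic radical ring-opening of cyclopropanol 7 (C3–C5 broken, C3–O formed).
- 7 ⇐ Kulinkovich alkene-exchange cyclopropanation of methyl dodecanoate 5 with arylbutene 4 (C5–C3 and C5–C4 formed); 4 ⇐ benzylic chloride 2 + allylmagnesium bromide 3.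
- Ring order: cyclopropane (step 3), then the 1,2-dioxolane (step 4); both are opened again, and only the purchased benzene ring remains in 12.

Key step: step 4

Remark: 7, 8, 9 and 10 are racemic (9 also a mixture of diastereomers), which is of no consequence because 12 has no stereocentre; 12 is written as the diketone although it will exist largely as its chelated enol tautomer.

**Step 1**
Reactants: 1 4-benzyloxy-3-methoxybenzyl alcohol
Product: 2 4-benzyloxy-3-methoxybenzyl chloride
Conditions: SOCl2 (1.2 equiv), CH2Cl2, 0 °C → rt; volatiles removed, used crude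
Reagents that add atoms: thionyl chloride, O=S(Cl)Cl
Why: Deoxychlorination of a primary benzylic alcohol with SOCl2 runs through the chlorosulfite and is fast for this electron-rich ring, while both aryl ethers are inert; the sensitive chloride is not stored.

**Step 2**
Reactants: 2 4-benzyloxy-3-methoxybenzyl chloride; 3 allylmagnesium bromide
Product: 4 4-(4-benzyloxy-3-methoxyphenyl)but-1-ene
Conditions: THF/Et2O, 0 °C → rt; aq. NH4Cl
Reagents that add atoms: none
Why: Grignard alkylation of the reactive benzylic chloride by allylmagnesium bromide (SN2-type sp3–sp3 coupling) forms the C1–C2 bond and leaves a terminal alkene whose two carbons become C3 and C4.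

**Step 3**
Reactants: 4 4-(4-benzyloxy-3-methoxyphenyl)but-1-ene; 5 methyl dodecanoate
Product: 7 (1R*,2R*)-2-[2-(4-benzyloxy-3-methoxyphenyl)ethyl]-1-undecylcyclopropan-1-ol, via titanacyclopropane 6 (not isolated)
Conditions: ClTi(OiPr)3 (1 equiv), cyclohexylmagnesium chloride (4.5 equiv, slow addition), THF, rt; aq. NH4Cl
Reagents that add atoms: none
Why: Kulinkovich cyclopropanation under alkene-exchange conditions: cyclohexylmagnesium chloride and ClTi(OiPr)3 give a cyclohexene titanacyclopropane that trades its hindered alkene for the terminal alkene of 4 to give 6, which adds twice to the ester carbonyl as a 1,2-dicarbanion and forms the C5–C4 and C5–C3 bonds, the ring closure placing undecyl and arylethyl cis (hydroxyl trans to the side chain) as is usual for this reaction, in racemic form because no chiral element is present.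

**Step 4**
Reactants: 7 (1R*,2R*)-2-[2-(4-benzyloxy-3-methoxyphenyl)ethyl]-1-undecylcyclopropan-1-ol
Product: 9 5-[2-(4-benzyloxy-3-methoxyphenyl)ethyl]-3-undecyl-1,2-dioxolan-3-ol (racemic diastereomer mixture), via hydroperoxy ketone 8 (not isolated)
Conditions: Mn(acac)2 (2 mol %), O2 (1 atm), benzene, rt
Reagents that add atoms: dioxygen, O=O
Why: O2 oxidises Mn(acac)2 to a trivalent manganese species that binds the cyclopropanol as its alkoxide; one-electron oxidation gives the cyclopropyloxy radical, β-scission of the C3–C5 ring bond leaves the C5 ketone and a secondary radical at C3, and this radical captures O2 to a peroxyl radical that is reduced and protonated to hydroperoxide 8 while divalent manganese returns to the cycle. The closest known reaction type is the manganese-catalysed aerobic ring-opening of 1,2-disubstituted Kulinkovich cyclopropanols to cyclic peroxyhemiketals. The dioxolane ring closes by 5-exo-trig addition of the terminal hydroperoxide oxygen to the C5 carbonyl (hemiketal formation, a ring–chain equilibrium expected to lie on the ring side). The two new stereocentres are not controlled, C3 being set by O2 capture at a planar radical without facial bias and the hemiketal carbon C5 being free to equilibrate, which is acceptable because both are erased in steps 5 and 6. The selectivity needed is cleavage of C3–C5 over C4–C5, and the arylethyl substituent on C3 secures it by making that bond the weaker one and the resulting radical secondary instead of primary. The benzyl ether keeps a free phenol from reducing peroxyl radicals or binding manganese, and the reaction is stopped at full conversion so that benzylic C–H bonds are not autoxidised.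

**Step 5**
Reactants: 9 5-[2-(4-benzyloxy-3-methoxyphenyl)ethyl]-3-undecyl-1,2-dioxolan-3-ol
Product: 10 1-(4-benzyloxy-3-methoxyphenyl)-3-hydroxyhexadecan-5-one (racemic)
Conditions: PPh3 (1.1 equiv), THF, 0 °C → rt
Reagents that add atoms: none
Why: Phosphine reduction of a peroxide: PPh3 attacks the O–O bond, one oxygen leaves as the phosphine oxide and the hemiketal that remains collapses to the C5 ketone, giving the β-hydroxy ketone under neutral conditions that should not dehydrate it.

**Step 6**
Reactants: 10 1-(4-benzyloxy-3-methoxyphenyl)-3-hydroxyhexadecan-5-one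
Product: 11 1-(4-benzyloxy-3-methoxyphenyl)hexadecane-3,5-dione
Conditions: Dess–Martin periodinane (1.1 equiv), CH2Cl2, 0 °C → rt; aq. Na2S2O3/NaHCO3
Reagents that add atoms: none
Why: Dess–Martin oxidation of the secondary C3 alcohol gives the 1,3-diketone under mild, non-basic conditions that avoid retro-aldol cleavage, and holding the periodinane to a slight excess keeps the C4 methylene of the product from further oxidation.

**Step 7**
Reactants: 11 1-(4-benzyloxy-3-methoxyphenyl)hexadecane-3,5-dione
Product: 12 [12]-gingerdione, 1-(4-hydroxy-3-methoxyphenyl)hexadecane-3,5-dione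
Conditions: H2 (1 atm), 10% Pd/C, EtOAc, rt
Reagents that add atoms: none
Why: Catalytic hydrogenolysis of the aryl benzyl ether over Pd/C frees the phenol, and the aryl methyl ether and the enolised 1,3-diketone are not expected to be reduced at 1 atm.

**Compound list**

1 | 4-benzyloxy-3-methoxybenzyl alcohol | COc1cc(CO)ccc1OCc1ccccc1 | starting material
2 | 4-benzyloxy-3-methoxybenzyl chloride | COc1cc(CCl)ccc1OCc1ccccc1 | intermediate
3 | allylmagnesium bromide | C=CC[Mg]Br | starting material
4 | 4-(4-benzyloxy-3-methoxyphenyl)but-1-ene | C=CCCc1ccc(OCc2ccccc2)c(OC)c1 | intermediate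
5 | methyl dodecanoate | CCCCCCCCCCCC(=O)OC | starting material
6 | 2-[2-(4-benzyloxy-3-methoxyphenyl)ethyl]-1,1-di(propan-2-yloxy)titanacyclopropane (racemic, not isolated) | CC(C)O[Ti]1(OC(C)C)CC1CCc1ccc(OCc2ccccc2)c(OC)c1 | intermediate
7 | (1R*,2R*)-2-[2-(4-benzyloxy-3-methoxyphenyl)ethyl]-1-undecylcyclopropan-1-ol (racemic; undecyl and arylethyl cis, OH trans to the arylethyl group; one enantiomer drawn) | CCCCCCCCCCC[C@@]1(O)C[C@H]1CCc1ccc(OCc2ccccc2)c(OC)c1 | intermediate
8 | 1-(4-benzyloxy-3-methoxyphenyl)-3-hydroperoxyhexadecan-5-one (racemic, not isolated) | CCCCCCCCCCCC(=O)CC(OO)CCc1ccc(OCc2ccccc2)c(OC)c1 | intermediate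
9 | 5-[2-(4-benzyloxy-3-methoxyphenyl)ethyl]-3-undecyl-1,2-dioxolan-3-ol (racemic mixture of diastereomers) | CCCCCCCCCCCC1(O)CC(CCc2ccc(OCc3ccccc3)c(OC)c2)OO1 | intermediate
10 | 1-(4-benzyloxy-3-methoxyphenyl)-3-hydroxyhexadecan-5-one (racemic) | CCCCCCCCCCCC(=O)CC(O)CCc1ccc(OCc2ccccc2)c(OC)c1 | intermediate
11 | 1-(4-benzyloxy-3-methoxyphenyl)hexadecane-3,5-dione | CCCCCCCCCCCC(=O)CC(=O)CCc1ccc(OCc2ccccc2)c(OC)c1 | intermediate
12 | [12]-gingerdione, 1-(4-hydroxy-3-methoxyphenyl)hexadecane-3,5-dione | CCCCCCCCCCCC(=O)CC(=O)CCc1ccc(O)c(OC)c1 | target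

**Total step count:** 7
**Longest linear sequence:** 7 steps (1 → 12); ester 5 enters without prior steps.

**Steps most likely to fail**

1. Step 4 (key step). The radical sequence may leak before the peroxide is secured: peroxyl radicals or trivalent manganese may attack benzylic C–H bonds, the hydroperoxy ketone may fragment further, or the catalyst may stall so that conversion stays incomplete. Fallback, from 7 back to the route at 10:
   - Cyclopropanol 7 would be opened by ligand-transfer oxidation with FeCl3 (2.2 equiv, DMF, 0 °C). This cleaves the same C3–C5 bond and delivers chlorine to the secondary radical, giving racemic 1-(4-benzyloxy-3-methoxyphenyl)-3-chlorohexadecan-5-one F1.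
   - NaOAc in MeOH at reflux should eliminate HCl to (E)-1-(4-benzyloxy-3-methoxyphenyl)hexadec-3-en-5-one F2.
   - CuCl-catalysed conjugate borylation (B2pin2, NaOtBu, DPEphos, MeOH, THF, rt) would place boron on C3, giving racemic 1-(4-benzyloxy-3-methoxyphenyl)-3-(4,4,5,5-tetramethyl-1,3,2-dioxaborolan-2-yl)hexadecan-5-one F3.
   - NaBO3·4H2O in THF/H2O oxidises the C–B bond to the β-hydroxy ketone 10, from which steps 6 and 7 follow unchanged.

2. Step 3. Alkene exchange at titanium may be incomplete, so that the ester is consumed by cyclohexyl transfer, reduction or plain Grignard addition before the titanacycle of 4 has formed. Fallback, from 4 back to the route at 7: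
   - Hydroboration of 4 with 9-BBN (THF, rt) would give 9-[4-(4-benzyloxy-3-methoxyphenyl)butyl]-9-borabicyclo[3.3.1]nonane F4, oxidised in the same flask (NaOH, H2O2) to 4-(4-benzyloxy-3-methoxyphenyl)butan-1-ol F5.
   - Appel bromination (CBr4, PPh3, CH2Cl2) gives 1-benzyloxy-4-(4-bromobutyl)-2-methoxybenzene F6.
   - Mg in THF gives [4-(4-benzyloxy-3-methoxyphenyl)butyl]magnesium bromide F7.
   - Slow addition of this Grignard reagent (2.2 equiv) to ester 5 and Ti(OiPr)4 in THF at rt is the classical Kulinkovich reaction. The dialkyltitanium loses one alkyl group as the alkane and becomes titanacyclopropane 6 directly, with no exchange step, and 6 gives 7.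

3. Step 6. Over-oxidation may set in once the diketone has formed, at the doubly activated C4 methylene, or the acetic acid released may dehydrate 10 before it is oxidised. Fallback, from 9 back to the route at 11, bypassing steps 5 and 6:
   - KOH in MeOH (0 °C → rt) should convert the peroxyhemiketal into racemic trans-1-{3-[2-(4-benzyloxy-3-methoxyphenyl)ethyl]oxiran-2-yl}dodecan-1-one F8. The open form 8 loses hydroperoxide anion to the enone, which is re-attacked in a Weitz–Scheffer epoxidation.
   - Pd(PPh3)4 with 1,2-bis(diphenylphosphino)ethane in toluene at 80–100 °C then isomerises the α,β-epoxy ketone to the 1,3-diketone 11. Zerovalent palladium opens the Cα–O bond, and β-hydride elimination followed by reductive elimination gives the second carbonyl.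

**Further compounds**

F1 | step 4 | 1-(4-benzyloxy-3-methoxyphenyl)-3-chlorohexadecan-5-one (racemic) | CCCCCCCCCCCC(=O)CC(Cl)CCc1ccc(OCc2ccccc2)c(OC)c1
F2 | step 4 | (E)-1-(4-benzyloxy-3-methoxyphenyl)hexadec-3-en-5-one | CCCCCCCCCCCC(=O)/C=C/CCc1ccc(OCc2ccccc2)c(OC)c1
F3 | step 4 | 1-(4-benzyloxy-3-methoxyphenyl)-3-(4,4,5,5-tetramethyl-1,3,2-dioxaborolan-2-yl)hexadecan-5-one (racemic) | CCCCCCCCCCCC(=O)CC(B1OC(C)(C)C(C)(C)O1)CCc1ccc(OCc2ccccc2)c(OC)c1
F4 | step 3 | 9-[4-(4-benzyloxy-3-methoxyphenyl)butyl]-9-borabicyclo[3.3.1]nonane (not isolated) | COc1cc(CCCCB2C3CCCC2CCC3)ccc1OCc1ccccc1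
F5 | step 3 | 4-(4-benzyloxy-3-methoxyphenyl)butan-1-ol | OCCCCc1ccc(OCc2ccccc2)c(OC)c1
F6 | step 3 | 1-benzyloxy-4-(4-bromobutyl)-2-methoxybenzene | BrCCCCc1ccc(OCc2ccccc2)c(OC)c1
F7 | step 3 | [4-(4-benzyloxy-3-methoxyphenyl)butyl]magnesium bromide | Br[Mg]CCCCc1ccc(OCc2ccccc2)c(OC)c1
F8 | step 6 | trans-1-{3-[2-(4-benzyloxy-3-methoxyphenyl)ethyl]oxiran-2-yl}dodecan-1-one (racemic) | CCCCCCCCCCCC(=O)[C@H]1O[C@@H]1CCc1ccc(OCc2ccccc2)c(OC)c1
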